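All runs are calculated from invented constants; noise was put on by code.

- A closed flask loses no substrate: at any moment it is free, in target, or in whatever target goes on to form.

| flask | substrate | gas phase | remark | time |
|---|---|---|---|---|
| summer | 0.78 M | 200 mM (held) | run made earlier |  |
| midnight | 1.2 M | 200 mM (held) | run made earlier |  |
| flask | 0.56 M | 200 mM (held) |  | 8.0 h |

- summer (time / h: target / %): 1.50: 48.8; 3.00: 40.9; 5.00: 32.0; 6.00: 29.0; 8.00: 24.3; 10.0: 22.0
- midnight (time / h: target / %): 0.833: 38.6; 1.33: 42.7; 2.00: 39.9; 4.00: 29.2; 6.00: 22.0; 10.0: 15.7

(standard deviation of a reading: 0.5 percentage points)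

- at the start none of the gas phase is in solution

- Wednesday's: doubling the saturation concentration of gas phase, all else as stated
- Tuesday's: doubling the transfer coefficient of the gas phase, all else as stated

- amount of target at 8.0 h, in percent of the substrate charged
- the change that raises the amount of target at 8.0 h, in percent of the substrate charged most ("none" if none brings more than 2 percentage points) (Wednesday's / Tuesday's / none)
- amount of target at 8.0 h, in percent of the substrate charged, after Wednesday's

- I take the inverse of c(target) against time, because a straight line there marks a loss that goes with the square of c(target). Over the late readings its slope is 0.385 L mol⁻¹ h⁻¹ in the summer run and 0.409 L mol⁻¹ h⁻¹ in the midnight run, so I carry the mean, 0.397 L mol⁻¹ h⁻¹.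
- Run back to the start, these lines give target as 64.7% and 68.4% of the charge. My reading is a pre-equilibrium: over the late readings, with the gas held, substrate binds gas quickly and reversibly, and target and free substrate keep a fixed ratio.
- The rest is the free share, the part of free substrate plus target that stays unbound on those late lines: 33.4%. If free substrate attacks target, the loss goes with c(substrate) times c(target), which at a fixed ratio is a square, and the slope goes with the free share.
- For this flask, the inverse of c(target) is the inverse of the bound part of the charge plus slope times time. My answer is 30.5%.
- In my reading Wednesday's doubles the bound-to-free ratio, so the free share becomes 20.1% and the slope 0.238 L mol⁻¹ h⁻¹, which gives 43.1%. In the same reading Tuesday's leaves that ratio alone, so I choose Wednesday's.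
- The forecast says 29.5% (27.5% to 32%), names Wednesday's, and gives 32.5% (29.5% to 36.5%) after it: “More dissolved gas should favour the productive step early”. My figure after Wednesday's stands above its range.
- The flask gives 29.8%. Wednesday's adds 12 percentage points, reaching 42.0%, and Tuesday's changes it by −0.042 points.

    gas phase ⇌ dissolved gas, rate k1*(csat - [dissolved gas]) (kL = 0.00600 s⁻¹)
    substrate + dissolved gas ⇌ target (K = 12.0 L mol⁻¹, k = 0.00200 L mol⁻¹ s⁻¹)
    substrate + target → side product (k = 2.10 × 10⁻⁴ L mol⁻¹ s⁻¹)

- At 8.00 h this flask holds 12.0% substrate and 29.8% target, a free share of 28.7%. The neighbour flask, charged with 0.14 M, a quarter of this charge, shows 29.1% at 8.00 h. The same line, with my free share of 33.4% and slope of 0.397 L mol⁻¹ h⁻¹, gives that neighbour 51.4%, and the neighbour flask holds 52.5% target.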